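**Plan**

- Cuts, in retrosynthetic order (germacranolide numbering): the two crotonate O–acyl bonds; the oxirane oxygen and the C2=C3 bond; the lactone C12=O and the O–C6 bond, leading back to a C12 allylic alcohol and an (E)-C5=C6 alkene; then a retro-[3,3] shift that cuts C3–C4 and re-joins C1–C6.
- Enabling feature: the C1 ketone and the O-bearing C6 lie 1,6 across the ten-membered ring with four carbons on either side. The six carbons C1–C10–C9–C8–C7–C6, with C14 on C10 and the C11/C12/C13 unit on C7, are the carvone skeleton. C1–C6 can therefore be the σ-bond of a 3-oxido-1,5-diene whose arms are vinyl (C2–C3) and (Z)-propenyl (C5–C4–C15).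
- Forward ring order: carvone six-membered ring (oxygenated at C10, C9, C8; arms added at C6, then C1) → ten-membered carbocycle by 6→10 ring expansion (step 12) → tetrahydrofuran (O–C6) → oxirane → lactone carbonyl → esters.
- Stereochemistry: C7 from (R)-carvone; C10, C9, C8 from two hydroxyl-directed epoxidations and trans-diaxial openings on the cyclohexane; C4 from the chair [3,3] transition state with a (Z)-propenyl arm; C6 from 5-exo O-radical closure anti to ring bond C7–C8; C2/C3 from peripheral peroxide attack on the (Z)-enone.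

Key step: step 12

Remark: the target is read as (2S,3S,4R,6R,7S,8S,9R,10S) with (E)-but-2-enoates, and ring carbons of all intermediates carry the target's numbers (C1 = carvone C=O carbon, C10 = methyl-bearing carbon, C7 = isopropenyl-bearing carbon). Aldehyde 16 is racemic and used in excess; 17 and 18 are drawn as one Felkin diastereomer, since C5 and C4 are destroyed in step 12 and only their relative configuration matters.

**Route**

Step 1
Reactants: 1 (R)-(−)-carvone
Product: 2 (1R,5R)-cis-carveol
Conditions: NaBH4, CeCl3·7H2O, MeOH, −20 °C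
Reagents that add atoms: none
Why: Luche 1,2-reduction, in which axial hydride delivery should give the equatorial C1–OH cis to the isopropenyl group.

Step 2
Reactants: 2 (1R,5R)-cis-carveol
Product: 3 cis-carveol 9,10-epoxide (oxirane, C1–OH and isopropenyl all on one face)
Conditions: VO(acac)2 (cat.), t-BuOOH, toluene, 0 °C → rt
Reagents that add atoms: tert-butyl hydroperoxide CC(C)(C)OO
Why: Vanadium-catalysed hydroxyl-directed epoxidation delivers oxygen syn to C1–OH, which places the future C10–O cis to the C7 side chain and leaves the isopropenyl alkene untouched.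

Step 3
Reactants: 3 cis-carveol 9,10-epoxide
Product: 5 cis-1,10-diol with a C8=C9 alkene (both OH cis to isopropenyl), via hydroxy selenide 4 (not isolated)
Conditions: (PhSe)2, NaBH4, EtOH, reflux; then 30% H2O2, THF, 0 °C → rt
Reagents that add atoms: none
Why: Epoxide-to-allylic-alcohol transposition, in which the selenolate opens the oxirane trans-diaxially at the secondary C9 and selenoxide syn-elimination can only run toward C8 because C10 is quaternary.

Step 4
Reactants: 5 cis-1,10-diol with a C8=C9 alkene
Product: 6 10-hydroxy C1 ketone with a C8=C9 alkene (C10–OH cis to isopropenyl)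
Conditions: IBX, DMSO, rt
Reagents that add atoms: none
Why: IBX oxidises the secondary alcohol without cleaving the 1,2-diol and leaves the tertiary C10–OH, giving a ketone whose only enolisable position is C6.

Step 5
Reactants: 6 10-hydroxy C1 ketone with a C8=C9 alkene
Product: 8 C8/C9/C10-triol ketone (C8–OH and C10–OH cis and C9–OH trans to isopropenyl), via syn-epoxy ketone 7 (not isolated)
Conditions: VO(acac)2 (cat.), t-BuOOH, CH2Cl2, 0 °C; then HClO4 (cat.), THF/H2O, rt
Reagents that add atoms: tert-butyl hydroperoxide CC(C)(C)OO; water O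
Why: C10–OH-directed epoxidation followed by Fürst–Plattner trans-diaxial opening by water at C9 (attack at C8 would need an axial isopropenyl group and a syn-axial C14 methyl) should set C8–O cis and C9–O trans to the side chain.

Step 6
Reactants: 8 C8/C9/C10-triol ketone
Product: 10 8,10-O-di-tert-butylsilylene 9-O-TBS ketone, via silylene alcohol 9 (not isolated)
Conditions: t-Bu2Si(OTf)2, 2,6-lutidine, CH2Cl2, 0 °C; then TBSOTf, −78 → 0 °C
Reagents that add atoms: di-tert-butylsilyl bis(trifluoromethanesulfonate) CC(C)(C)[Si](OS(=O)(=O)C(F)(F)F)(OS(=O)(=O)C(F)(F)F)C(C)(C)C; tert-butyldimethylsilyl trifluoromethanesulfonate CC(C)(C)[Si](C)(C)OS(=O)(=O)C(F)(F)F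
Why: Only the syn-diaxial C8/C10 diol can be bridged as a six-membered silylene, which locks the chair with the C7 side chain equatorial and resists silyl migration; TBSOTf then caps the remaining axial C9–OH.

Step 7
Reactants: 10 8,10-O-di-tert-butylsilylene 9-O-TBS ketone
Product: 11 C12 allylic alcohol (2-(hydroxymethyl)vinyl group on C7)
Conditions: SeO2 (cat.), t-BuOOH, CH2Cl2, rt
Reagents that add atoms: tert-butyl hydroperoxide CC(C)(C)OO (oxygen carried by catalytic selenium dioxide O=[Se]=O)
Why: Selenium dioxide ene/[2,3] allylic hydroxylation of the isopropenyl methyl group, the only alkene in 10 and one whose alternative allylic C7–H is a hindered methine.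

Step 8
Reactants: 12 propanal; 13 tert-butylamine
Product: 14 N-tert-butylpropan-1-imine
Conditions: MgSO4, Et2O, 0 °C → rt
Reagents that add atoms: none
Why: Simple imine condensation driven by removal of water.

Step 9
Reactants: 14 N-tert-butylpropan-1-imine
Product: 16 rac-2-(tert-butyldimethylsilyl)propanal, via α-silyl aldimine 15 (not isolated)
Conditions: LDA, THF, −78 → 0 °C; TBSCl, −78 °C → rt; then AcOH/NaOAc buffer, H2O/pentane, 0 °C
Reagents that add atoms: tert-butyldimethylsilyl chloride CC(C)(C)[Si](C)(C)Cl; water O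
Why: C-silylation of the metalated aldimine and buffered hydrolysis should give the α-silyl aldehyde, which the bulky silyl group makes isolable.

Step 10
Reactants: 11 C12 allylic alcohol; 16 rac-2-(tert-butyldimethylsilyl)propanal
Product: 17 C6 aldol adduct (C6–C5 bond trans to the C7 side chain; C5–OH/C4–Si in the Felkin relationship)
Conditions: LDA (2.2 equiv), THF, −78 °C; 16 (3 equiv), −78 °C; aq. NH4Cl at −78 °C
Reagents that add atoms: none
Why: The lithium enolate (C6 is the only enolisable carbon) should add from the face opposite the silylene bridge, and Felkin–Anh attack anti to silicon fixes the C5/C4 relationship that later gives the (Z)-alkene by Peterson syn-elimination.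

Step 11
Reactants: 17 C6 aldol adduct
Product: 18 C1 vinyl carbinol (vinyl equatorial and trans to the C6 arm; C1–OH axial)
Conditions: CH2=CHMgBr (excess), CeCl3, THF, −78 → 0 °C
Reagents that add atoms: vinylmagnesium bromide C=C[Mg]Br
Why: Organocerium 1,2-addition to the hindered ketone, with equatorial attack expected because the axial C9–OTBS blocks the axial trajectory, so the two arms end up trans-diequatorial.

Step 12
Reactants: 18 C1 vinyl carbinol
Product: 21 (4S,5E)-cyclodec-5-en-1-one (C12–OH free; silyl groups intact), via (Z)-propenyl dienol 19 (not isolated), via dipotassium enolate 20 (not isolated)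
Conditions: KH (excess), 18-crown-6, THF, 0 → 50 °C; aq. NH4Cl
Reagents that add atoms: none
Why: KH first triggers Peterson syn-elimination of the potassium β-oxidosilane (Felkin adduct → (Z)-propenyl arm), and the tertiary potassium alkoxide then undergoes the charge-accelerated [3,3] shift (anionic oxy-Cope) that breaks C1–C6 and forms C3–C4, giving the enolate and, on protonation, the ketone. The closest known reaction types are the anionic oxy-Cope ring expansion of trans-1,2-dialkenylcyclohexanols to (E)-cyclodec-5-enones and the base-induced syn-elimination of β-hydroxysilanes. No ring is closed end to end: the ten-membered ring arises by 6→10 ring expansion (four carbons inserted between C1 and C6) through a chair transition state fused trans-diequatorially to the silylene-locked cyclohexane. The new stereocentre C4 is set because the (Z)-methyl sits axial in that chair and C3–C4 forms on the allyl face from which C1 departs, which with the C6 configuration should give 4S; C5=C6 is E because ring bond C6–C7 is equatorial in the chair. The step needs chair over boat, the trans arrangement of the arms and no competing 1,5-diene; these are secured by the conformational lock, by the facial control in steps 10 and 11, and by saturating C8–C9 beforehand, while the quaternary C10 keeps the enolate regiodefined toward C2.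

Step 13
Reactants: 21 (4S,5E)-cyclodec-5-en-1-one
Product: 22 6,12-epoxy compound (3-methylenetetrahydrofuran trans-fused at C6–C7; C5 now CH2)
Conditions: [Ir(dF(CF3)ppy)2(5,5′-d(CF3)bpy)]PF6 (cat.), Bu4P+ dialkyl phosphate (cat.), 2,4,6-triisopropylbenzenethiol (cat.), PhCF3, blue LEDs, rt
Reagents that add atoms: none
Why: Photocatalytic proton-coupled electron transfer hydroetherification, in which the C12 alkoxy radical closes 5-exo onto C6 and C5 takes hydrogen from the thiol; the tether can reach C6 only from the side-chain face, anti to ring bond C7–C8, which should give the trans-fused 6R ether.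

Step 14
Reactants: 22 6,12-epoxy compound
Product: 24 (2Z)-cyclodec-2-en-1-one, via 2-phenylselanyl ketone 23 (not isolated)
Conditions: LiHMDS, THF, −78 °C; PhSeCl; then 30% H2O2, pyridine, CH2Cl2, 0 °C
Reagents that add atoms: none
Why: Regiospecific enolisation toward C2 (C10 is quaternary), α-selenenylation and selenoxide syn-elimination, with the less strained (Z)-enone expected in the ten-membered ring.

Step 15
Reactants: 24 (2Z)-cyclodec-2-en-1-one
Product: 25 (2S,3S)-2,3-epoxy ketone
Conditions: t-BuOOH, KH (cat.), THF, −20 → 0 °C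
Reagents that add atoms: tert-butyl hydroperoxide CC(C)(C)OO
Why: Weitz–Scheffer nucleophilic epoxidation, in which the peroxide should attack C3 from the peripheral face, anti to ring bond C4–C5 with C4–H eclipsing the (Z)-alkene (A1,3 strain), to give the cis-oxirane trans to C15; the unactivated C11=C13 alkene is inert.

Step 16
Reactants: 25 (2S,3S)-2,3-epoxy ketone
Product: 26 silyl-protected α-methylene-γ-butyrolactone (6,12-olide)
Conditions: CrO3·3,5-dimethylpyrazole (excess), CH2Cl2, −20 °C
Reagents that add atoms: chromium trioxide O=[Cr](=O)=O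
Why: Chromium(VI) allylic oxidation of the ether CH2 (both allylic and α to oxygen), a known conversion of 3-methylenetetrahydrofurans into α-methylene lactones that oxirane, ketone and silyl ethers should tolerate.

Step 17
Reactants: 26 silyl-protected α-methylene-γ-butyrolactone
Product: 27 C8/C9/C10-triol lactone
Conditions: HF·pyridine, pyridine/THF, 0 °C → rt
Reagents that add atoms: none
Why: Fluoride-mediated cleavage of the silylene and the TBS ether under buffered, weakly acidic conditions that avoid retro-aldol and α-ketol chemistry of the hydroxy ketone.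

Step 18
Reactants: 27 C8/C9/C10-triol lactone
Product: 28 target CNP0253228.1
Conditions: (E)-crotonic anhydride (3 equiv), DMAP (cat.), pyridine, CH2Cl2, 0 °C → rt
Reagents that add atoms: (E)-but-2-enoic anhydride C/C=C/C(=O)OC(=O)/C=C/C
Why: DMAP-catalysed acylation of the two secondary alcohols, which the hindered tertiary α-ketol OH should not undergo, and using the anhydride without strong base avoids deconjugation of the crotonyl group.

**Compound list**

1 | (R)-(−)-carvone, (5R)-2-methyl-5-(prop-1-en-2-yl)cyclohex-2-en-1-one | O=C1C(C)=CC[C@@H](C(C)=C)C1 | starting material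
2 | (1R,5R)-cis-carveol (C1–OH cis to isopropenyl) | O[C@H]1C(C)=CC[C@@H](C(C)=C)C1 | intermediate
3 | cis-carveol 9,10-epoxide (oxirane syn to C1–OH and to isopropenyl) | O[C@H]1[C@@]2(C)O[C@H]2C[C@@H](C(C)=C)C1 | intermediate
4 | hydroxy selenide: C1,C10-cis-diol with C9–SePh trans to both OH (not isolated) | O[C@H]1[C@@](C)(O)[C@H]([Se]c2ccccc2)C[C@@H](C(C)=C)C1 | intermediate
5 | cis-1,10-diol with C8=C9 alkene: 2-methyl-5-(prop-1-en-2-yl)cyclohex-3-ene-1,2-diol, both OH cis to isopropenyl | O[C@H]1[C@@](C)(O)C=C[C@@H](C(C)=C)C1 | intermediate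
6 | 2-hydroxy-2-methyl-5-(prop-1-en-2-yl)cyclohex-3-en-1-one, OH cis to isopropenyl | O=C1[C@@](C)(O)C=C[C@@H](C(C)=C)C1 | intermediate
7 | 8,9-epoxide of 6, oxirane syn to C10–OH (not isolated) | O=C1[C@@](C)(O)[C@H]2O[C@H]2[C@@H](C(C)=C)C1 | intermediate
8 | triol ketone: C10–OH and C8–OH cis, C9–OH trans to isopropenyl | O=C1[C@@](C)(O)[C@H](O)[C@@H](O)[C@@H](C(C)=C)C1 | intermediate
9 | 8,10-O-di-tert-butylsilylene derivative of 8 with free C9–OH (not isolated) | O=C1[C@@]2(C)O[Si](C(C)(C)C)(C(C)(C)C)O[C@H]([C@H]2O)[C@@H](C(C)=C)C1 | intermediate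
10 | 8,10-O-di-tert-butylsilylene 9-O-TBS ketone | O=C1[C@@]2(C)O[Si](C(C)(C)C)(C(C)(C)C)O[C@H]([C@H]2O[Si](C)(C)C(C)(C)C)[C@@H](C(C)=C)C1 | intermediate
11 | C12 allylic alcohol of 10 (3-hydroxyprop-1-en-2-yl group on C7) | O=C1[C@@]2(C)O[Si](C(C)(C)C)(C(C)(C)C)O[C@H]([C@H]2O[Si](C)(C)C(C)(C)C)[C@@H](C(CO)=C)C1 | intermediate
12 | propanal | CCC=O | starting material
13 | tert-butylamine | CC(C)(C)N | starting material
14 | (E)-N-tert-butylpropan-1-imine | CC/C=N/C(C)(C)C | intermediate
15 | rac-N-tert-butyl-2-(tert-butyldimethylsilyl)propan-1-imine (not isolated) | CC(/C=N/C(C)(C)C)[Si](C)(C)C(C)(C)C | intermediate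
16 | rac-2-(tert-butyldimethylsilyl)propanal | CC(C=O)[Si](C)(C)C(C)(C)C | intermediate
17 | aldol adduct: C6 bears CH(OH)–CH(SiMe2t-Bu)–CH3 trans to the C7 side chain, Felkin C5/C4 | O=C1[C@@]2(C)O[Si](C(C)(C)C)(C(C)(C)C)O[C@H]([C@H]2O[Si](C)(C)C(C)(C)C)[C@@H](C(CO)=C)[C@@H]1[C@H](O)[C@@H](C)[Si](C)(C)C(C)(C)C | intermediate
18 | C1 vinyl carbinol of 17 (vinyl trans to the C6 arm, C1–OH axial) | C=C[C@@]1(O)[C@@]2(C)O[Si](C(C)(C)C)(C(C)(C)C)O[C@H]([C@H]2O[Si](C)(C)C(C)(C)C)[C@@H](C(CO)=C)[C@@H]1[C@H](O)[C@@H](C)[Si](C)(C)C(C)(C)C | intermediate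
19 | trans-1-vinyl-6-[(Z)-prop-1-enyl]cyclohexanol, formed as its potassium alkoxide (not isolated) | C=C[C@@]1(O)[C@@]2(C)O[Si](C(C)(C)C)(C(C)(C)C)O[C@H]([C@H]2O[Si](C)(C)C(C)(C)C)[C@@H](C(CO)=C)[C@@H]1/C=C\C | intermediate
20 | dipotassium C1 enolate/C12 alkoxide of 21 (not isolated) | [K+].[K+].[O-]/C1=C\C[C@H](C)/C=C/[C@H](C(C[O-])=C)[C@@H]2O[Si](C(C)(C)C)(C(C)(C)C)O[C@@]1(C)[C@@H]2O[Si](C)(C)C(C)(C)C | intermediate
21 | (4S,5E)-cyclodec-5-en-1-one: 4-methyl, 7-(3-hydroxyprop-1-en-2-yl), 8,10-O-silylene, 9-OTBS, 10-methyl | O=C1CC[C@H](C)/C=C/[C@H](C(CO)=C)[C@@H]2O[Si](C(C)(C)C)(C(C)(C)C)O[C@@]1(C)[C@@H]2O[Si](C)(C)C(C)(C)C | intermediate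
22 | 6,12-epoxy compound: 3-methylenetetrahydrofuran trans-fused at C6–C7 of the cyclodecanone | C=C1CO[C@@H]2C[C@@H](C)CCC(=O)[C@@]3(C)O[Si](C(C)(C)C)(C(C)(C)C)O[C@H]([C@H]3O[Si](C)(C)C(C)(C)C)[C@@H]12 | intermediate
23 | 2-phenylselanyl ketone of 22, C2 epimers (not isolated) | C=C1CO[C@@H]2C[C@@H](C)CC([Se]c3ccccc3)C(=O)[C@@]4(C)O[Si](C(C)(C)C)(C(C)(C)C)O[C@H]([C@H]4O[Si](C)(C)C(C)(C)C)[C@@H]12 | intermediate
24 | (2Z)-enone of 22 | C=C1CO[C@@H]2C[C@@H](C)/C=C\C(=O)[C@@]3(C)O[Si](C(C)(C)C)(C(C)(C)C)O[C@H]([C@H]3O[Si](C)(C)C(C)(C)C)[C@@H]12 | intermediate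
25 | (2S,3S)-2,3-epoxy ketone (cis-oxirane trans to C15) | C=C1CO[C@@H]2C[C@@H](C)[C@@H]3O[C@@H]3C(=O)[C@@]4(C)O[Si](C(C)(C)C)(C(C)(C)C)O[C@H]([C@H]4O[Si](C)(C)C(C)(C)C)[C@@H]12 | intermediate
26 | silyl-protected 6,12-olide (α-methylene-γ-butyrolactone) | C=C1C(=O)O[C@@H]2C[C@@H](C)[C@@H]3O[C@@H]3C(=O)[C@@]4(C)O[Si](C(C)(C)C)(C(C)(C)C)O[C@H]([C@H]4O[Si](C)(C)C(C)(C)C)[C@@H]12 | intermediate
27 | 8,9,10-triol lactone | C=C1C(=O)O[C@@H]2C[C@@H](C)[C@@H]3O[C@@H]3C(=O)[C@@](C)(O)[C@H](O)[C@@H](O)[C@@H]12 | intermediate
28 | CNP0253228.1, (2S,3S,4R,6R,7S,8S,9R,10S)-2,3-epoxy-10-hydroxy-1-oxo-8,9-bis[(E)-but-2-enoyloxy]germacr-11(13)-en-6,12-olide | C=C1C(=O)O[C@@H]2C[C@@H](C)[C@@H]3O[C@@H]3C(=O)[C@@](C)(O)[C@H](OC(=O)/C=C/C)[C@@H](OC(=O)/C=C/C)[C@@H]12 | target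

**Count and risks**

Total step count: 18. Longest linear sequence: 16 (steps 1–7 and 10–18 from (R)-carvone).

Steps most likely to fail:

1. Step 12. The syn-elimination of the potassium β-oxidosilane may lag behind or compete with fragmentation of the trialkoxide, and any leakage of anti-Felkin adduct from step 10 would send an (E)-propenyl arm into the [3,3] shift and erode C4. The fallback sets out from 11 and comes back at 19, using a cross-coupling instead of the aldol/Peterson pair. The ketone enolate of 11 is alkenylated with (Z)-1-bromopropene (Pd2(dba)3, a bulky biaryl phosphine, LiHMDS 2.2 equiv, THF, rt; alkene geometry retained) to give the α-(Z)-propenyl ketone F1. Vinylcerium addition as in step 11 then gives 19 as an isolated compound, which is treated with KH/18-crown-6 alone to reach 21.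

2. Step 13. The O-centred radical may abstract the activated C8–H (1,5-hydrogen transfer) faster than it adds to C6, or the excited catalyst may be quenched unproductively. The fallback sets out from 21 and comes back at 22 by ionic cyclisation instead of radical closure: iodoetherification (NIS, NaHCO3, MeCN, 0 °C; anti addition, O to C6 and I to C5) gives the 5-iodo ether F2, and reductive deiodination (Bu3SnH, Et3B/air, toluene, 0 °C) gives 22.

3. Step 7. The selenium ene reaction may take the ring hydrogen at C7 instead of a methyl hydrogen, or over-oxidise to the enal. The fallback sets out from 10 and comes back at 11 by electrophilic chlorination and substitution: ene-type chlorination (Ca(OCl)2, solid CO2, CH2Cl2/H2O, 0 °C) gives the allylic chloride F3, displacement with KOAc/18-crown-6 (MeCN, 60 °C) gives the allylic acetate F4, and methanolysis (K2CO3, MeOH, 0 °C) gives 11.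

Further compounds
F1 | step 12 | α-(Z)-propenyl ketone: 11 with a (Z)-prop-1-enyl group on C6 trans to the C7 side chain | O=C1[C@@]2(C)O[Si](C(C)(C)C)(C(C)(C)C)O[C@H]([C@H]2O[Si](C)(C)C(C)(C)C)[C@@H](C(CO)=C)[C@@H]1/C=C\C
F2 | step 13 | 5-iodo ether: 22 with iodine on C5, anti to the C6–O bond | C=C1CO[C@@H]2[C@H](I)[C@@H](C)CCC(=O)[C@@]3(C)O[Si](C(C)(C)C)(C(C)(C)C)O[C@H]([C@H]3O[Si](C)(C)C(C)(C)C)[C@@H]12
F3 | step 7 | allylic chloride: 10 with a 3-chloroprop-1-en-2-yl group on C7 | O=C1[C@@]2(C)O[Si](C(C)(C)C)(C(C)(C)C)O[C@H]([C@H]2O[Si](C)(C)C(C)(C)C)[C@@H](C(CCl)=C)C1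
F4 | step 7 | allylic acetate: 10 with a 3-acetoxyprop-1-en-2-yl group on C7 | O=C1[C@@]2(C)O[Si](C(C)(C)C)(C(C)(C)C)O[C@H]([C@H]2O[Si](C)(C)C(C)(C)C)[C@@H](C(COC(C)=O)=C)C1
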